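| setting | dusk | autumn | flask |
|---|---|---|---|
| starting complex | 0.070 M | 0.11 M | 0.050 M |
| incoming ligand | 0.15 M | 0.15 M | 0.150 M |
| remark | run made earlier | run made earlier |  |
| time |  |  | 8.0 d |

| run | time / d | complex with one exchanged / % | complex with three exchanged / % |
|---|---|---|---|
| dusk | 0.500 | 22.7 | 16.2 |
| dusk | 1.67 | 15.6 | 12.0 |
| dusk | 3.00 | 11.6 | 8.3 |
| dusk | 4.00 | 9.8 | 7.0 |
| dusk | 6.00 | 6.9 | 4.7 |
| dusk | 8.00 | 6.5 | 3.1 |
| autumn | 1.25 | 17.3 | 5.2 |
| autumn | 2.50 | 12.7 | 2.1 |
| autumn | 4.00 | 9.7 | 1.5 |
| autumn | 5.00 | 8.5 | 0.9 |
| autumn | 6.00 | 7.4 | 1.2 |
| autumn | 8.00 | 6.3 | 0.5 |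

(scatter of a reading: 0.3 percentage points)



- equivalents of incoming ligand to starting complex, everything else as given, that leave most complex with one exchanged at 8.0 d
- the amount of complex with one exchanged then, in percent of the starting complex charged
- the amount of complex with one exchanged with the amounts as given

- The dusk run gives 1.46 /d for the fade, the daily rise of the reciprocal of the fraction of the charge standing as complex with one exchanged.
- A steady fade is an apparent second-order fall: the share lost per day is the fade times the fraction present. In the dusk run that is 0.332 /d at the first reading and 0.0952 /d at the last, a slowing by a factor 3.49, which is the fall of the fraction itself.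
- The autumn run, with more starting complex but the same incoming ligand, reads 1.50 /d, about the same. Both runs hold the incoming ligand at one charge, so the fade is read for that charge.
- The slowing accumulates as a sum of reciprocals. Starting from the first autumn reading, the dusk fade gives 6.38 % at 8.0 d, and the autumn run read 6.3 %. This flask has the same incoming ligand but less starting complex; taking the fade over unchanged, my own estimate for it is also 6.38 %.
- The forecast differs: 3 % as charged, and a best of 12 % at 1.2 equiv, holding that “the dilute 0.05 M charge slows the scrambling”.
- The flask gives 5.94 % as charged, and a best of 13.1 % at 0.434 equiv.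

    complex with two exchanged + incoming ligand ⇌ leaving ligand + complex with three exchanged (K = 2.90, k = 4.90 /M/h)
    complex with one exchanged + incoming ligand ⇌ leaving ligand + complex with two exchanged (K = 1.90, k = 3.30 /M/h)
    starting complex + incoming ligand ⇌ leaving ligand + complex with one exchanged (K = 1.50, k = 2.50 /M/h)
    starting complex + complex with three exchanged → side product (k = 1.60 /M/h)
    incoming ligand ⇌ dormant form (K = 0.670, k = 0.190 /h)

- Between 0.800 d and 8.00 d this flask shows a fade of 1.59 /d. A second flask, charged with 0.0250 M of starting complex and the same incoming ligand, holds 5.74 % of complex with one exchanged at 8.0 d, against the 6.38 % that the same fade estimates. In this flask at 8.00 d, the step between complex with two exchanged and complex with three exchanged, taken alone and both ways together, relaxes with a half-life of 0.0785 d, far shorter than the 3.83 d of the slowest mode of the whole flask.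

The runs are calculated for an exercise; scatter was added.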